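**Retrosynthetic overview**

1. Target 14 ← hydrogenolysis of the 3,4'-di-O-benzyl flavone 13 ← Baker–Venkataraman rearrangement and cyclodehydration (closes ring C) of the mono-aroyl ester 11, made from the symmetric ketone 9 and 4-(benzyloxy)benzoyl chloride 10 (ring B is bought).
2. 9 ← para-selective O-methylation of acylphloroglucinol 8 ← Claisen-mode folding of the open-chain triketo ester 7, which closes ring A by the C4a–C8a bond (equally readable as C4a–C5, since 8 and 9 are symmetric).
3. Feature used: in ring A the oxygen-bearing carbons C8a, C7 and C5 correspond to carbonyl carbons of a polyketide-like chain, while C8 and C6 (the two flanking methoxylated carbons) and C4a (which carries C4) correspond to the sp3 carbons between them; chain C1–C8 of 7 maps onto C8a, C8, C7, C6, C5, C4a, C4, C3.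
4. 7 ← ketal hydrolysis of 6 ← γ-acylation of the dianion of 2 with ketal ester 4; 2 from self-condensation of methyl methoxyacetate 1, 4 from keto ester 3.
5. Ring order: ring A (step 5), then ring C (step 8); ring B arrives intact in 10.

Key step: step 5

Remark on the chemistry: 2, 6, 7 and 12 are drawn as keto forms but will be largely enolised, and their methine centres are configurationally labile. This has no consequence, because these carbons become sp2 and the target has no stereocentre.

**Route**

Step 1
Reactants: 1 methyl methoxyacetate (two molecules)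
Product: 2 methyl 2,4-dimethoxy-3-oxobutanoate
Conditions: NaH (0.55 equiv), THF, 0 °C → reflux; then aq. HCl, 0 °C
Reagents that add atoms: none
Why: Claisen ester self-condensation, in which the sodium enolate of 1 acylates a second molecule of 1 and the equilibrium is drawn forward by deprotonation of the β-keto ester formed; this is a long-established way to this compound.

Step 2
Reactants: 3 ethyl 4-(benzyloxy)-3-oxobutanoate
Product: 4 ethyl 2-[2-(benzyloxymethyl)-1,3-dioxolan-2-yl]acetate
Conditions: ethane-1,2-diol (1.5 equiv), p-TsOH·H2O (cat.), toluene, reflux, Dean–Stark trap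
Reagents that add atoms: ethane-1,2-diol, OCCO
Why: Acid-catalysed ketalisation with azeotropic removal of water masks the ketone as a 1,3-dioxolane, so that the ester can later act as a pure acyl donor; the ester and the benzyl ether are inert.

Step 3
Reactants: 2 methyl 2,4-dimethoxy-3-oxobutanoate (2.2 equiv); 4 ethyl 2-[2-(benzyloxymethyl)-1,3-dioxolan-2-yl]acetate (1.0 equiv)
Product: 6 methyl 6-[2-(benzyloxymethyl)-1,3-dioxolan-2-yl]-2,4-dimethoxy-3,5-dioxohexanoate, via dilithium dienolate 5 (not isolated)
Conditions: LiN(i-Pr)2 (4.4 equiv), THF, −78 → −20 °C; then 4, −78 → 0 °C; AcOH quench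
Reagents that add atoms: none
Why: γ-Acylation of a β-keto ester dianion by an ester (Claisen-type C-acylation): the second deprotonation places the most reactive carbanion on the methoxylated C4, the dioxolane keeps the donor's ketone from enolising, and the excess of 5 serves as base for the more acidic diketone product (the surplus 2 should be recoverable).

Step 4
Reactants: 6 methyl 6-[2-(benzyloxymethyl)-1,3-dioxolan-2-yl]-2,4-dimethoxy-3,5-dioxohexanoate
Product: 7 methyl 8-(benzyloxy)-2,4-dimethoxy-3,5,7-trioxooctanoate
Conditions: 2 M aq. HCl/THF (1:2), rt; used without delay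
Reagents that add atoms: water, O
Why: Acid-catalysed ketal hydrolysis frees the C7 ketone, while the benzyl ether, the methyl ester and the enolised 1,3-dicarbonyl units should tolerate dilute acid at room temperature.

Step 5
Reactants: 7 methyl 8-(benzyloxy)-2,4-dimethoxy-3,5,7-trioxooctanoate
Product: 8 2-(benzyloxy)-1-(2,4,6-trihydroxy-3,5-dimethoxyphenyl)ethan-1-one
Conditions: Mg(OMe)2 (4 equiv), degassed MeOH, argon, rt → 55 °C; then 1 M aq. HCl, 0 °C
Reagents that add atoms: none
Why: Mg(OMe)2 turns 7 into a magnesium polyenolate in which the C6 methylene, the only unsubstituted carbon flanked by two ketones, attacks the C1 ester carbonyl; loss of methoxide gives a 2-acylcyclohexane-1,3,5-trione whose C2 and C4 methines enolise at once to the aromatic acylphloroglucinol 8, creating the C4a–C8a bond of the flavone. The closest known reaction is the base-mediated Claisen-mode (Dieckmann-type) cyclisation of 3,5,7-trioxoalkanoate esters, and of the related 6-(2-oxoalkyl)-4-hydroxy-2-pyranones, to acylphloroglucinols, applied here to a chain with methoxyls on C2 and C4. Ring A closes in a 6-exo-trig manner, the enolate carbon adding to an ester C=O that lies outside the new ring. No stereocentre is created, and the labile C2 and C4 centres of 7 disappear on aromatisation. The selectivity needed is Claisen closure over the aldol fold (C2 onto the C7 ketone) and over O-acylation to a 2-pyranone: the C2 methoxyl makes the aldol adduct quaternary at C2, so it cannot dehydrate to an arene and reverts by retro-aldol; methoxide in methanol reopens any pyranone to the methyl ester; and only the Claisen product leaves the equilibria irreversibly as an aromatic phenoxide. The C8 methylene is only singly activated and the C3 ketone lies between two enolised methines, so the other aldol fold (C8 onto C3) should not compete.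

Step 6
Reactants: 8 2-(benzyloxy)-1-(2,4,6-trihydroxy-3,5-dimethoxyphenyl)ethan-1-one
Product: 9 2-(benzyloxy)-1-(2,6-dihydroxy-3,4,5-trimethoxyphenyl)ethan-1-one
Conditions: Me2SO4 (1.05 equiv), K2CO3 (1.1 equiv), acetone, argon, 0 °C → rt
Reagents that add atoms: dimethyl sulfate, COS(=O)(=O)OC
Why: Williamson-type O-methylation under carbonate control: the 4-hydroxyl, para to the acyl group, is the most acidic and the only one that cannot hydrogen-bond to the carbonyl, so one equivalent of base and of dimethyl sulfate should alkylate it selectively.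

Step 7
Reactants: 9 2-(benzyloxy)-1-(2,6-dihydroxy-3,4,5-trimethoxyphenyl)ethan-1-one; 10 4-(benzyloxy)benzoyl chloride (1.05 equiv)
Product: 11 2-[2-(benzyloxy)acetyl]-3-hydroxy-4,5,6-trimethoxyphenyl 4-(benzyloxy)benzoate
Conditions: Et3N (1.2 equiv), DMAP (0.05 equiv), CH2Cl2, 0 °C
Reagents that add atoms: none
Why: DMAP-catalysed O-acylation of one of the two equivalent ortho phenols; the remaining hydroxyl is held in a hydrogen bond to the ketone and is much less nucleophilic, so one equivalent of acid chloride should stop at the monoester.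

Step 8
Reactants: 11 2-[2-(benzyloxy)acetyl]-3-hydroxy-4,5,6-trimethoxyphenyl 4-(benzyloxy)benzoate
Product: 13 3-(benzyloxy)-2-[4-(benzyloxy)phenyl]-5-hydroxy-6,7,8-trimethoxy-4H-chromen-4-one, via 1,3-diketone 12 (not isolated)
Conditions: LiN(SiMe3)2 (3.3 equiv), THF, −78 → 0 °C; then AcOH (excess), H2SO4 (cat.), THF distilled off, 60 °C
Reagents that add atoms: none
Why: Baker–Venkataraman rearrangement (the α-benzyloxy ketone enolate attacks the neighbouring aryl ester carbonyl and moves the aroyl group from O to C), followed by acid-catalysed cyclodehydration of the o-hydroxyaryl 1,3-diketone, which closes ring C; either of the two equivalent phenols gives the same flavone.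

Step 9
Reactants: 13 3-(benzyloxy)-2-[4-(benzyloxy)phenyl]-5-hydroxy-6,7,8-trimethoxy-4H-chromen-4-one
Product: 14 3,5,4'-trihydroxy-6,7,8-trimethoxyflavone
Conditions: H2 (1 atm), 10% Pd/C, EtOAc/MeOH (1:1), rt
Reagents that add atoms: none
Why: Catalytic hydrogenolysis cleaves both benzyl ethers (the 3-O-benzyl enol ether and the 4'-O-benzyl aryl ether), while the methyl ethers and the conjugated chromenone should be untouched under one atmosphere of hydrogen at room temperature.

**Compound list**

1 | methyl methoxyacetate | COCC(=O)OC | starting material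
2 | methyl 2,4-dimethoxy-3-oxobutanoate | COCC(=O)C(OC)C(=O)OC | intermediate
3 | ethyl 4-(benzyloxy)-3-oxobutanoate | CCOC(=O)CC(=O)COCc1ccccc1 | starting material
4 | ethyl 2-[2-(benzyloxymethyl)-1,3-dioxolan-2-yl]acetate | CCOC(=O)CC1(COCc2ccccc2)OCCO1 | intermediate
5 | dilithium 1,2,4-trimethoxybuta-1,3-diene-1,3-bis(olate) (dianion of 2) | [Li+].[Li+].COC=C([O-])C(OC)=C([O-])OC | intermediate
6 | methyl 6-[2-(benzyloxymethyl)-1,3-dioxolan-2-yl]-2,4-dimethoxy-3,5-dioxohexanoate | COC(=O)C(OC)C(=O)C(OC)C(=O)CC1(COCc2ccccc2)OCCO1 | intermediate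
7 | methyl 8-(benzyloxy)-2,4-dimethoxy-3,5,7-trioxooctanoate | COC(=O)C(OC)C(=O)C(OC)C(=O)CC(=O)COCc1ccccc1 | intermediate
8 | 2-(benzyloxy)-1-(2,4,6-trihydroxy-3,5-dimethoxyphenyl)ethan-1-one | COc1c(O)c(OC)c(O)c(C(=O)COCc2ccccc2)c1O | intermediate
9 | 2-(benzyloxy)-1-(2,6-dihydroxy-3,4,5-trimethoxyphenyl)ethan-1-one | COc1c(OC)c(O)c(C(=O)COCc2ccccc2)c(O)c1OC | intermediate
10 | 4-(benzyloxy)benzoyl chloride | O=C(Cl)c1ccc(OCc2ccccc2)cc1 | starting material
11 | 2-[2-(benzyloxy)acetyl]-3-hydroxy-4,5,6-trimethoxyphenyl 4-(benzyloxy)benzoate | COc1c(OC)c(O)c(C(=O)COCc2ccccc2)c(OC(=O)c2ccc(OCc3ccccc3)cc2)c1OC | intermediate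
12 | 2-(benzyloxy)-1-[4-(benzyloxy)phenyl]-3-(2,6-dihydroxy-3,4,5-trimethoxyphenyl)propane-1,3-dione | COc1c(OC)c(O)c(C(=O)C(OCc2ccccc2)C(=O)c2ccc(OCc3ccccc3)cc2)c(O)c1OC | intermediate
13 | 3-(benzyloxy)-2-[4-(benzyloxy)phenyl]-5-hydroxy-6,7,8-trimethoxy-4H-chromen-4-one | COc1c(OC)c(O)c2c(=O)c(OCc3ccccc3)c(-c3ccc(OCc4ccccc4)cc3)oc2c1OC | intermediate
14 | 3,5,4'-trihydroxy-6,7,8-trimethoxyflavone | COc1c(OC)c(O)c2c(=O)c(O)c(-c3ccc(O)cc3)oc2c1OC | target

**Step count**

Total steps: 9. Longest linear sequence: 8 (steps 1, 3, 4, 5, 6, 7, 8, 9).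

**Steps most likely to fail, with fallbacks**

Step 5 (key cyclisation). The open chain may be cut by retro-Claisen attack of methoxide at the C3 or C5 ketone, both activated by α-methoxyls, or the free triketo ester may decompose during its isolation, before C-acylation takes place. The fallback carries the chain as a 2-pyranone and sets out from 6. DBU in refluxing toluene should lactonise the 3,5-dioxo ester (enol oxygen at C5 onto the ester, a standard 4-hydroxy-2-pyranone synthesis) to give 6-{[2-(benzyloxymethyl)-1,3-dioxolan-2-yl]methyl}-4-hydroxy-3,5-dimethoxy-2H-pyran-2-one F1. Aqueous HCl in THF then removes the dioxolane to give 6-[3-(benzyloxy)-2-oxopropyl]-4-hydroxy-3,5-dimethoxy-2H-pyran-2-one F2, a stable and purifiable surrogate of 7. Heating F2 with Mg(OMe)2 in methanol, the known rearrangement of 6-(2-oxoalkyl)-4-hydroxy-2-pyranones to acylphloroglucinols, should open the lactone inside the magnesium chelate and reclose it in the Claisen mode, so that the triketo ester is never handled as a free compound. The sequence comes back to the route at 8.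

Step 3 (dianion acylation). Proton transfer from the α-methylene of ester 4 to the dianion, followed by β-elimination that opens the dioxolane, may take the place of C-acylation, and the acidic product consumes dianion. The fallback sets out from 2 and uses acyl donors without a ketal. Dianion 5 is acetylated with N-methoxy-N-methylacetamide, whose tetrahedral adduct is stable until work-up, to give methyl 2,4-dimethoxy-3,5-dioxohexanoate F3. Three equivalents of LiN(i-Pr)2 should then convert F3 into trilithium 1,2,4-trimethoxyhexa-1,3,5-triene-1,3,5-tris(olate) F4, whose terminal carbanion is acylated with 2-(benzyloxy)-N-methoxy-N-methylacetamide; this is the known terminal acylation of 3,5-dioxoalkanoate trianions. Acidic work-up gives the triketo ester directly, so the route is rejoined at 7 and steps 2 and 4 are no longer needed.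

Step 6 (selective methylation). Methylation at an ortho hydroxyl, or double methylation, may compete, because only one of the two ortho hydroxyls is hydrogen-bonded to the carbonyl at any time. The fallback postpones the methylation to the flavone stage, where the 5-hydroxyl is firmly chelated, and sets out from 8. Excess 10 in pyridine with DMAP should give 2-[2-(benzyloxy)acetyl]-4,6-dimethoxybenzene-1,3,5-triyl tris[4-(benzyloxy)benzoate] F5. Baker–Venkataraman rearrangement with LiN(SiMe3)2 in THF should give 2-(benzyloxy)-1-[4-(benzyloxy)phenyl]-3-{2-hydroxy-3,5-dimethoxy-4,6-bis[4-(benzyloxy)benzoyloxy]phenyl}propane-1,3-dione F6. Cyclodehydration in AcOH with catalytic H2SO4 should then give 3-(benzyloxy)-2-[4-(benzyloxy)phenyl]-6,8-dimethoxy-4-oxo-4H-chromene-5,7-diyl bis[4-(benzyloxy)benzoate] F7. KOH in aqueous MeOH/THF removes the two remaining aroyl groups to give 3-(benzyloxy)-2-[4-(benzyloxy)phenyl]-5,7-dihydroxy-6,8-dimethoxy-4H-chromen-4-one F8. Me2SO4 and K2CO3 in acetone should then methylate only the unchelated 7-hydroxyl, a classical selective reaction of 5,7-dihydroxyflavones, and the route is rejoined at 13.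

**Further compounds**

F1 | step 5 | 6-{[2-(benzyloxymethyl)-1,3-dioxolan-2-yl]methyl}-4-hydroxy-3,5-dimethoxy-2H-pyran-2-one | COc1c(O)c(OC)c(CC2(COCc3ccccc3)OCCO2)oc1=O
F2 | step 5 | 6-[3-(benzyloxy)-2-oxopropyl]-4-hydroxy-3,5-dimethoxy-2H-pyran-2-one | COc1c(O)c(OC)c(CC(=O)COCc2ccccc2)oc1=O
F3 | step 3 | methyl 2,4-dimethoxy-3,5-dioxohexanoate | COC(=O)C(OC)C(=O)C(OC)C(C)=O
F4 | step 3 | trilithium 1,2,4-trimethoxyhexa-1,3,5-triene-1,3,5-tris(olate) (trianion of F3) | [Li+].[Li+].[Li+].COC([O-])=C(OC)C([O-])=C(OC)C([O-])=C
F5 | step 6 | 2-[2-(benzyloxy)acetyl]-4,6-dimethoxybenzene-1,3,5-triyl tris[4-(benzyloxy)benzoate] | COc1c(OC(=O)c2ccc(OCc3ccccc3)cc2)c(OC)c(OC(=O)c2ccc(OCc3ccccc3)cc2)c(C(=O)COCc2ccccc2)c1OC(=O)c1ccc(OCc2ccccc2)cc1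
F6 | step 6 | 2-(benzyloxy)-1-[4-(benzyloxy)phenyl]-3-{2-hydroxy-3,5-dimethoxy-4,6-bis[4-(benzyloxy)benzoyloxy]phenyl}propane-1,3-dione | COc1c(O)c(C(=O)C(OCc2ccccc2)C(=O)c2ccc(OCc3ccccc3)cc2)c(OC(=O)c2ccc(OCc3ccccc3)cc2)c(OC)c1OC(=O)c1ccc(OCc2ccccc2)cc1
F7 | step 6 | 3-(benzyloxy)-2-[4-(benzyloxy)phenyl]-6,8-dimethoxy-4-oxo-4H-chromene-5,7-diyl bis[4-(benzyloxy)benzoate] | COc1c(OC(=O)c2ccc(OCc3ccccc3)cc2)c(OC)c2oc(-c3ccc(OCc4ccccc4)cc3)c(OCc3ccccc3)c(=O)c2c1OC(=O)c1ccc(OCc2ccccc2)cc1
F8 | step 6 | 3-(benzyloxy)-2-[4-(benzyloxy)phenyl]-5,7-dihydroxy-6,8-dimethoxy-4H-chromen-4-one | COc1c(O)c(OC)c2oc(-c3ccc(OCc4ccccc4)cc3)c(OCc3ccccc3)c(=O)c2c1O
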